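**Retrosynthetic overview**
1. Target ⇒ β-keto bridged lactam (C8–OH comes from the ketone) ⇒ oxidative 1,2-shift of C1 from C9a to C9 in a tuberostemonine-type tetracyclic enaminone. This one step contracts ring C (6→5), expands ring B (5→6), and creates the twisted lactam and quaternary C9.
2. Tetracycle ⇒ ring C by enamine→butenolide Michael closure (C1–C12). It runs in the same pot as a three-component union (C9–C10, C10–C11) of a pyrrolo[1,2-a]azepin-8-one, propanal and 3-methyl-2-silyloxyfuran.
3. Pyrroloazepinone ⇒ [4+3] annulation (N4–C5, C8–C9) of a 2-methyl-1-pyrroline with spiro-cyclopropyl Meldrum's acid.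
4. Pyrroline with its lactone ⇒ vinylogous Mannich reaction of the same silyloxyfuran with the sulfinimine of 4-oxopentanal, then hydrogenation.
5. Ring order: side-chain lactone → B → A → D attached, C closed → contraction/expansion to cyclopentane, piperidinone and bridged azepanone.

Assumption: the target is treated as a rearranged tuberostemonine-type alkaloid whose presumed biosynthesis is (i) vinylogous Mannich attachment of the lactone at C3, (ii) C1–C12 closure by enamine-to-butenolide Michael addition, (iii) oxidation at C8/C9 with a 1,2-shift of C1 from the carbinolamine carbon C9a to C9; Stemona numbering is used (N4; C1–C3; C5–C9; C9a = lactam C=O; C10 bears ethyl C16–C17; C11–C15 fused lactone; C18–C22 side-chain lactone).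

**Step 1**
Reactants: 1 3-methylfuran-2(5H)-one
Product: 2 tert-butyl(dimethyl)[(3-methylfuran-2-yl)oxy]silane
Conditions: TBSOTf, Et3N, CH2Cl2, 0 °C
Reagents that add atoms: tert-butyldimethylsilyl triflate, CC(C)(C)[Si](C)(C)OS(=O)(=O)C(F)(F)F
Why: Soft enolisation and O-silylation give the aromatic 2-silyloxyfuran, the γ-nucleophilic dienolate equivalent used for both lactone units; no stereocentre is formed.

**Step 2**
Reactants: 3 5-hydroxypentan-2-one
Product: 4 4-oxopentanal
Conditions: IBX, EtOAc, 80 °C
Reagents that add atoms: none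
Why: IBX oxidation of the primary alcohol stops at the aldehyde and leaves the methyl ketone untouched; no stereocentre is formed.

**Step 3**
Reactants: 4 4-oxopentanal; 5 (S)-2-methylpropane-2-sulfinamide
Product: 6 (S,E)-2-methyl-N-(4-oxopentylidene)propane-2-sulfinamide
Conditions: CuSO4, CH2Cl2, rt
Reagents that add atoms: none
Why: Ellman condensation is chemoselective for the aldehyde over the ketone and gives the E-sulfinimine that carries the only auxiliary of the route.

**Step 4**
Reactants: 6 (S,E)-2-methyl-N-(4-oxopentylidene)propane-2-sulfinamide; 2 tert-butyl(dimethyl)[(3-methylfuran-2-yl)oxy]silane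
Product: 7 (S)-2-methyl-N-{(1R)-1-[(2R)-4-methyl-5-oxo-2,5-dihydrofuran-2-yl]-4-oxopentyl}propane-2-sulfinamide
Conditions: TMSOTf (20 mol %), CH2Cl2, −78 °C; aq NaHCO3
Reagents that add atoms: none
Why: In this vinylogous Mukaiyama–Mannich reaction the furan C5 attacks the s-cis sulfinimine anti to t-Bu in an open transition state (C3 = R), and 3-methyl-2-silyloxyfurans are known to add syn-selectively to tert-butanesulfinimines (C18 = R).

**Step 5**
Reactants: 7 (S)-2-methyl-N-{(1R)-1-[(2R)-4-methyl-5-oxo-2,5-dihydrofuran-2-yl]-4-oxopentyl}propane-2-sulfinamide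
Product: 8 (S)-2-methyl-N-{(1R)-1-[(2R,4R)-4-methyl-5-oxooxolan-2-yl]-4-oxopentyl}propane-2-sulfinamide
Conditions: H2 (1 atm), 10% Pd/C, EtOAc, rt
Reagents that add atoms: none
Why: Heterogeneous hydrogenation delivers H2 to the butenolide face opposite the C18 substituent and gives the cis-lactone (C20 = R), while ketone and sulfinamide survive.

**Step 6**
Reactants: 8 (S)-2-methyl-N-{(1R)-1-[(2R,4R)-4-methyl-5-oxooxolan-2-yl]-4-oxopentyl}propane-2-sulfinamide
Product: 10 (3R,5R)-3-methyl-5-[(2R)-5-methyl-3,4-dihydro-2H-pyrrol-2-yl]oxolan-2-one, via amino ketone hydrochloride 9 (not isolated)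
Conditions: HCl (4 M in dioxane), MeOH, 0 °C; then aq NaHCO3, CH2Cl2, rt
Reagents that add atoms: none
Why: Acidic methanolysis removes the sulfinyl group, and on neutralisation the γ-amino ketone condenses to the 1-pyrroline (ring B) faster than it can attack the lactone; C3 is untouched.

**Step 7**
Reactants: 10 (3R,5R)-3-methyl-5-[(2R)-5-methyl-3,4-dihydro-2H-pyrrol-2-yl]oxolan-2-one; 11 6,6-dimethyl-5,7-dioxaspiro[2.5]octane-4,8-dione
Product: 13 (3R)-3-[(2R,4R)-4-methyl-5-oxooxolan-2-yl]-2,3,6,7-tetrahydro-1H-pyrrolo[1,2-a]azepin-8(5H)-one, via iminium enolate betaine 12 (not isolated)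
Conditions: MeCN, rt, 12 h; then toluene, 110 °C
Reagents that add atoms: none
Why: Proposed new method: the sp2 nitrogen opens the doubly activated cyclopropane by homo-Michael addition as pyridine does (N4–C5), the betaine tautomerises to the exocyclic enamine whose C9 is acylated intramolecularly by the Meldrum's carbonyl (C8–C9; attack by C1 would give an anti-Bredt product), and loss of acetone and CO2 makes the vinylogous amide irreversibly; the closest known types are amine opening of Danishefsky's cyclopropane and Stork enamine acylation.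

**Step 8**
Reactants: 13 (3R)-3-[(2R,4R)-4-methyl-5-oxooxolan-2-yl]-2,3,6,7-tetrahydro-1H-pyrrolo[1,2-a]azepin-8(5H)-one; 14 propanal; 2 tert-butyl(dimethyl)[(3-methylfuran-2-yl)oxy]silane
Product: 17 (1S,3R,10S,11S,12R,13S,18R,20R)-8-oxo-9(9a)-ene tetracycle (rings A–D of the tuberostemonine type plus the C3 lactone), via propenyl dienaminone 15 (not isolated), via butenolide adduct 16 (not isolated)
Conditions: 14, TRIP N-triflylphosphoramide (10 mol %, the enantiomer that delivers the 10S,11S adduct), 4 Å MS, toluene, rt; 2, −40 °C; then 60 °C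
Reagents that add atoms: none
Why: Proposed new method: C9 of the enaminone condenses with propanal to an alkylidene-iminium paired with the chiral anion, 2 adds through C5 to C10 in an open transition state (catalyst control sets C10 S and C11 S, as in chiral-acid substitutions of 3-indolylmethanols and vinylogous Mukaiyama–Michael/Mannich reactions of silyloxyfurans), and on warming the C1-enamine tautomer closes ring C by intramolecular Michael addition to the butenolide syn to the tether (C12 R), A(1,2) strain between C8=O and ethyl enforcing the half-chair with C2 and C13 trans-diequatorial (C1 S) and external protonation of the lactone enol anti to C1 giving C13 S.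

**Step 9**
Reactants: 17 (1S,3R,10S,11S,12R,13S,18R,20R)-8-oxo-9(9a)-ene tetracycle
Product: 19 (1S,3R,9S,10S,11S,12R,13S,18R,20R)-8-oxo bridged lactam (8-dehydro target), via iodanyl carbinolamine 18 (not isolated)
Conditions: PhI(OH)OTs, MeCN–H2O (9:1), −20 to 0 °C
Reagents that add atoms: water, O
Why: Proposed new method: the vinylogous-amide oxygen binds I(III) to give an O-iodanyl enolonium iminium, water adds to C9a, and the carbinolamine collapses to the lactam while C1 migrates with retention from C9a to the electrophilic sp2 C9 with loss of PhI (aza-semipinacol shift), and because A(1,3) strain between O8 and ethyl allows only the ring-C chair with N4, C2 and C13 equatorial, C1 reaches the face that makes C9 S; the closest known types are I(III)/Tl(III) oxidative ring contraction of cyclic ketones via enol ethers, enolonium umpolung and the indole-to-spirooxindole rearrangement.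

**Step 10**
Reactants: 19 (1S,3R,9S,10S,11S,12R,13S,18R,20R)-8-oxo bridged lactam
Product: 20 CNP0120800.1 (1S,3R,8R,9S,10S,11S,12R,13S,18R,20R)
Conditions: NaBH4, CeCl3·7H2O, MeOH, −78 °C
Reagents that add atoms: none
Why: In this Luche-type reduction the ketone reacts faster than the lactones and the lactam, and hydride reaches C8 from the exo face next to the one-carbon C9a bridge (the other face is covered by the C1–C3 bridge with axial H1 and H3), which gives 8R.

**Compound list**
1 | 3-methylfuran-2(5H)-one | CC1=CCOC1=O | starting material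
2 | tert-butyl(dimethyl)[(3-methylfuran-2-yl)oxy]silane | Cc1ccoc1O[Si](C)(C)C(C)(C)C | intermediate
3 | 5-hydroxypentan-2-one | CC(=O)CCCO | starting material
4 | 4-oxopentanal | CC(=O)CCC=O | intermediate
5 | (S)-2-methylpropane-2-sulfinamide | CC(C)(C)[S@](=O)N | starting material
6 | (S,E)-2-methyl-N-(4-oxopentylidene)propane-2-sulfinamide | CC(C)(C)[S@](=O)/N=C/CCC(C)=O | intermediate
7 | (S)-2-methyl-N-{(1R)-1-[(2R)-4-methyl-5-oxo-2,5-dihydrofuran-2-yl]-4-oxopentyl}propane-2-sulfinamide | CC(=O)CC[C@H]([C@H]1C=C(C)C(=O)O1)N[S@@](=O)C(C)(C)C | intermediate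
8 | (S)-2-methyl-N-{(1R)-1-[(2R,4R)-4-methyl-5-oxooxolan-2-yl]-4-oxopentyl}propane-2-sulfinamide | CC(=O)CC[C@H]([C@H]1C[C@@H](C)C(=O)O1)N[S@@](=O)C(C)(C)C | intermediate
9 | (3R,5R)-5-[(1R)-1-amino-4-oxopentyl]-3-methyloxolan-2-one hydrochloride | CC(=O)CC[C@H]([C@H]1C[C@@H](C)C(=O)O1)[NH3+].[Cl-] | intermediate
10 | (3R,5R)-3-methyl-5-[(2R)-5-methyl-3,4-dihydro-2H-pyrrol-2-yl]oxolan-2-one | CC1=N[C@H](CC1)[C@H]1C[C@@H](C)C(=O)O1 | intermediate
11 | 6,6-dimethyl-5,7-dioxaspiro[2.5]octane-4,8-dione | CC1(C)OC(=O)C2(CC2)C(=O)O1 | starting material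
12 | betaine: N-[2-(2,2-dimethyl-4-oxido-6-oxo-1,3-dioxin-5-yl)ethyl]pyrrolinium derived from 10 (3R,18R,20R) | CC1=[N+](CCC2=C([O-])OC(C)(C)OC2=O)[C@H](CC1)[C@H]1C[C@@H](C)C(=O)O1 | intermediate
13 | (3R)-3-[(2R,4R)-4-methyl-5-oxooxolan-2-yl]-2,3,6,7-tetrahydro-1H-pyrrolo[1,2-a]azepin-8(5H)-one | O=C1CCCN2[C@H](CCC2=C1)[C@H]1C[C@@H](C)C(=O)O1 | intermediate
14 | propanal | CCC=O | starting material
15 | 9-[(E)-prop-1-enyl] derivative of 13 (neutral form of the alkylidene-iminium) | C/C=C/C1=C2CC[C@H]([C@H]3C[C@@H](C)C(=O)O3)N2CCCC1=O | intermediate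
16 | 9-{(1S)-1-[(2S)-4-methyl-5-oxo-2,5-dihydrofuran-2-yl]propyl} derivative of 13 | CC[C@H]([C@H]1OC(=O)C(C)=C1)C1=C2CC[C@H]([C@H]3C[C@@H](C)C(=O)O3)N2CCCC1=O | intermediate
17 | tetracyclic vinylogous amide: N4–C9a=C9–C8=O, ring C = C9a/C1/C12/C11/C10/C9, cis-fused α-methyl lactone at C11–C12, ethyl at C10; (1S,3R,10S,11S,12R,13S,18R,20R) | CC[C@@H]1[C@H]2OC(=O)[C@@H](C)[C@H]2[C@@H]2C[C@H]([C@H]3C[C@@H](C)C(=O)O3)N3CCCC(=O)C1=C23 | intermediate
18 | (9aS)-9a-hydroxy-8-O-[phenyl(tosyloxy)-λ3-iodanyl] 8(9)-enol of 17 | CC[C@@H]1[C@H]2OC(=O)[C@@H](C)[C@H]2[C@@H]2C[C@H]([C@H]3C[C@@H](C)C(=O)O3)N3CCCC(OI(c4ccccc4)OS(=O)(=O)c4ccc(C)cc4)=C1[C@@]23O | intermediate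
19 | 8-oxo bridged lactam (1-azabicyclo[4.3.1]decane-7,10-dione core, cyclopentane fused at C9–C1); (1S,3R,9S,10S,11S,12R,13S,18R,20R) | CC[C@@H]1[C@H]2OC(=O)[C@@H](C)[C@H]2[C@@H]2C[C@H]([C@H]3C[C@@H](C)C(=O)O3)N3CCCC(=O)[C@@]12C3=O | intermediate
20 | CNP0120800.1; (1S,3R,8R,9S,10S,11S,12R,13S,18R,20R) | CC[C@@H]1[C@H]2OC(=O)[C@@H](C)[C@H]2[C@@H]2C[C@H]([C@H]3C[C@@H](C)C(=O)O3)N3CCC[C@@H](O)[C@@]12C3=O | target

**Total steps:** 10. **Longest linear sequence:** 9 (steps 2–10, from 3).

**Steps most likely to fail**

Step 9 (oxidative 1,2-shift). The carbinolamine oxygen could close onto C9 instead, which would give net 9-hydroxylation. Tosylate could also be transferred to C9, or the product could suffer retro-Claisen cleavage. The fallback replaces the O-bound enolonium by an isolable carbon-bound leaving group and sets out from 17. NBS with catalytic LiBr in MeOH at −40 °C gives the 9-bromo-9a-methoxy N,O-acetal F5. Its C9 epimers interconvert by bromide-mediated Br+ transfer and can be separated. AgBF4 in wet CH2Cl2 then drives a silver-assisted quasi-Favorskii (semibenzilic) shift of C1 anti to bromide. Hydrolysis of the O-methyl lactim salt brings the route back at 19.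

Step 8 (three-component union and Michael closure). The enaminone could form a bis-adduct with propanal. The catalyst may not override the remote C3 centre, whose own bias at C1 is mismatched. The γ-carbon Michael closure could also be slow. The fallback changes the electrophile and the order of bond formation, and sets out from 13, using 2 and 14. A BF3·OEt2 vinylogous Mukaiyama aldol reaction of 2 with 14 gives 5-(1-hydroxypropyl)-3-methylfuran-2(5H)-one F3. MsCl/Et3N eliminates it to (5Z)-3-methyl-5-propylidenefuran-2(5H)-one F4. Compound 13 then adds through C9 to C10 of F4 (1,6-addition, Cu(II)–bis(oxazoline) or Sc(OTf)3). After γ-protonation, C1 adds 1,4 to C12 in a formal [3+3] annulation. The West-series diastereomers are separated by chromatography, and the route is rejoined at 17.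

Step 7 ([4+3] annulation). The hindered imine may open the cyclopropane slowly, or through the carbon of its enamine tautomer, which would give the regioisomeric enelactam. The betaine may also resist acylation. The fallback forms C8–C9 before N4–C5 and sets out from 8. Soft-enolisation acylation at the methyl group (MgBr2·OEt2, i-Pr2NEt, 4-chlorobutanoyl chloride) gives the chloro-1,3-diketone sulfinamide F1. HCl/MeOH followed by NaHCO3 gives the Z-configured NH-enaminone F2. Cs2CO3 with excess NaI in DMF at 100 °C closes ring A at nitrogen; any O-alkylation is reversible under iodide, whereas N-alkylation is not. This returns to the route at 13.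

**Further compounds**
F1 | step 7 | (S)-N-{(1R)-9-chloro-1-[(2R,4R)-4-methyl-5-oxooxolan-2-yl]-4,6-dioxononyl}-2-methylpropane-2-sulfinamide | ClCCCC(=O)CC(=O)CC[C@H]([C@H]1C[C@@H](C)C(=O)O1)N[S@@](=O)C(C)(C)C
F2 | step 7 | (3R,5R)-5-[(2R,5Z)-5-(5-chloro-2-oxopentylidene)pyrrolidin-2-yl]-3-methyloxolan-2-one | O=C(CCCCl)/C=C1\N[C@H](CC1)[C@H]1C[C@@H](C)C(=O)O1
F3 | step 8 | 5-(1-hydroxypropyl)-3-methylfuran-2(5H)-one (diastereomer mixture) | CCC(O)C1OC(=O)C(C)=C1
F4 | step 8 | (5Z)-3-methyl-5-propylidenefuran-2(5H)-one | CC/C=C1\OC(=O)C(C)=C1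
F5 | step 9 | (9R,9aS)-9-bromo-9a-methoxy-9,9a-dihydro derivative of 17 | CC[C@@H]1[C@H]2OC(=O)[C@@H](C)[C@H]2[C@@H]2C[C@H]([C@H]3C[C@@H](C)C(=O)O3)N3CCCC(=O)[C@]1(Br)[C@@]23OC
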